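## Retrosynthetic overview
1. Cut the C4–O–C4' ether on the side of the 5-hydroxy half. This gives a flavan-4-yl cation equivalent (4-benzothiazolylthio donor, 5-OH masked as an allyl ether) and intact (2S,4R)-5,6,7-trimethoxyflavan-4-ol as the O-nucleophile.
2. The trans-alcohol comes from (S)-5,6,7-trimethoxyflavanone by ketoreductase reduction. The donor comes from (S)-5-allyloxy-6,7-dimethoxyflavanone by NaBH4 reduction and Mitsunobu thiolation, and its C4 is reset in the coupling.
3. Both flavanones come from Rh-catalysed asymmetric 1,4-addition of phenylboronic acid to achiral chromones, which sets both C2 centres.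
4. Both chromones come from one 5,6,7-trimethoxychromone (OMe to O-allyl swap while still achiral), made from 3,4,5-trimethoxyphenol, AcOH and DMF-DMA.
5. Ring order: the benzene rings are bought. The only ring built is the pyranone, made once at the chromone stage, and it becomes the heterocycle of both halves.

Assumption: the SMILES reads as 2S,4R (2,4-trans) in both flavan halves; the ligand hand ((S), by the Hayashi quadrant model) and the (4R)-selective enzyme are confirmed by a short screen with chiral HPLC/CD control, the antipodal ligand being equally available.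

## Route

Step 1
Reactants: 1 3,4,5-trimethoxyphenol
Product: 2 1-(6-hydroxy-2,3,4-trimethoxyphenyl)ethan-1-one
Conditions: AcOH, BF3·OEt2 (3 equiv), 90 °C, 3 h; then H2O
Reagents that add atoms: acetic acid CC(=O)O
Why: In this BF3-mediated Friedel–Crafts (Fries-type) C-acylation the two free ring positions are equivalent, and the chelated o-hydroxyketone is deactivated towards a second acylation.

Step 2
Reactants: 2 1-(6-hydroxy-2,3,4-trimethoxyphenyl)ethan-1-one
Product: 3 (E)-3-(dimethylamino)-1-(6-hydroxy-2,3,4-trimethoxyphenyl)prop-2-en-1-one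
Conditions: DMF-DMA (2 equiv), toluene, 100 °C
Reagents that add atoms: N,N-dimethylformamide dimethyl acetal COC(OC)N(C)C
Why: In this enaminone condensation the acetyl CH3 is the only acidic C–H towards the amide acetal, and the chelated phenol is left untouched.

Step 3
Reactants: 3 (E)-3-(dimethylamino)-1-(6-hydroxy-2,3,4-trimethoxyphenyl)prop-2-en-1-one
Product: 4 5,6,7-trimethoxy-4H-chromen-4-one
Conditions: conc. HCl, CH2Cl2, 40 °C
Reagents that add atoms: none
Why: In this enaminone chromone synthesis the phenol adds to the protonated enaminone (6-endo oxa-Michael) and loss of Me2NH aromatises the pyranone ring.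

Step 4
Reactants: 4 5,6,7-trimethoxy-4H-chromen-4-one; 5 phenylboronic acid
Product: 6 (S)-5,6,7-trimethoxy-2-phenylchroman-4-one
Conditions: 5 (2.5 equiv), [RhCl(C2H4)2]2 (1.5 mol %), (S)-MeO-F12-BIPHEP (3.3 mol %), aq KOH (10 mol %), CH2Cl2/H2O, 25 °C; recrystallise
Reagents that add atoms: none
Why: In this Hayashi–Miyaura asymmetric 1,4-addition the phenyl–Rh(I) complex of the electron-poor C2-symmetric bisphosphine carbometallates one enantioface of C2=C3 and water protonates the oxa-π-allyl rhodium, which sets C2 as S (crystallised to >99 % ee), while fast room-temperature turnover avoids 1,2-addition and ring opening.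

Step 5
Reactants: 6 (S)-5,6,7-trimethoxy-2-phenylchroman-4-one
Product: 7 (2S,4R)-5,6,7-trimethoxy-2-phenylchroman-4-ol (2,4-trans)
Conditions: (R)-selective ketoreductase (KRED, NADPH-dependent alcohol dehydrogenase), NADP+ (cat.), i-PrOH (15 % v/v), K-phosphate buffer pH 7.0, MgSO4 (2 mM), DMSO (10 % v/v), 30 °C, N2 sweep
Reagents that add atoms: none
Why: In this ketoreductase-catalysed asymmetric carbonyl reduction the active site, not the substrate, decides which face of C4=O receives the NADPH hydride, which sets C4 as R and gives the 2,4-trans alcohol that hydride reagents do not give, and any trace of (2R)-ketone ends as a separable cis diastereomer.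

Step 6
Reactants: 4 5,6,7-trimethoxy-4H-chromen-4-one
Product: 9 5-hydroxy-6,7-dimethoxy-4H-chromen-4-one, via dichloroboron chelate 8 (not isolated)
Conditions: BCl3 (1.2 equiv), CH2Cl2, −78 → 0 °C; then ice-water
Reagents that add atoms: none
Why: In this chelation-directed aryl methyl ether cleavage boron bridges C4=O and the peri 5-OMe so that chloride removes only that methyl group, and because the substrate is still achiral nothing can racemise.

Step 7
Reactants: 9 5-hydroxy-6,7-dimethoxy-4H-chromen-4-one
Product: 10 5-(allyloxy)-6,7-dimethoxy-4H-chromen-4-one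
Conditions: allyl bromide (1.5 equiv), K2CO3 (2 equiv), DMF, 60 °C
Reagents that add atoms: allyl bromide C=CCBr
Why: This Williamson ether synthesis acts on the only OH in the molecule, and the allyl group cannot migrate, survives all later steps and leaves under neutral Pd(0) conditions.

Step 8
Reactants: 10 5-(allyloxy)-6,7-dimethoxy-4H-chromen-4-one; 5 phenylboronic acid
Product: 11 (S)-5-(allyloxy)-6,7-dimethoxy-2-phenylchroman-4-one
Conditions: 5 (2.5 equiv), [RhCl(C2H4)2]2 (1.5 mol %), (S)-MeO-F12-BIPHEP (3.3 mol %), aq KOH (10 mol %), CH2Cl2/H2O, 25 °C; recrystallise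
Reagents that add atoms: none
Why: This Hayashi–Miyaura asymmetric 1,4-addition works as in step 4 and sets C2 as S, and the unactivated allyl alkene is far slower than the enone towards aryl–Rh(I) at room temperature.

Step 9
Reactants: 11 (S)-5-(allyloxy)-6,7-dimethoxy-2-phenylchroman-4-one
Product: 12 (2S,4S)-5-(allyloxy)-6,7-dimethoxy-2-phenylchroman-4-ol (2,4-cis)
Conditions: NaBH4, THF/MeOH (4:1), 0 °C; pH 7 buffer quench
Reagents that add atoms: none
Why: This substrate-controlled borohydride reduction gives the 2,4-cis alcohol faster than any base-induced ring opening, and this C4 centre is provisional because step 11 erases it.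

Step 10
Reactants: 12 (2S,4S)-5-(allyloxy)-6,7-dimethoxy-2-phenylchroman-4-ol
Product: 13 2-{[(2S,4R)-5-(allyloxy)-6,7-dimethoxy-2-phenylchroman-4-yl]sulfanyl}-1,3-benzothiazole (2,4-trans)
Conditions: 2-mercaptobenzothiazole (1.3 equiv), PPh3, DIAD, THF, 0 °C → rt; Et3N-washed silica
Reagents that add atoms: 2-mercaptobenzothiazole Sc1nc2ccccc2s1
Why: This Mitsunobu thioetherification runs under neutral conditions, with the acidic soft thiol displacing the oxyphosphonium group with inversion, and the result is a storable donor whose C4 configuration does not matter later.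

Step 11
Reactants: 13 2-{[(2S,4R)-5-(allyloxy)-6,7-dimethoxy-2-phenylchroman-4-yl]sulfanyl}-1,3-benzothiazole (1.3 equiv); 7 (2S,4R)-5,6,7-trimethoxy-2-phenylchroman-4-ol (1.0 equiv)
Product: 15 5-O-allyl-beilschmieflavonoid B, via flavan-4-ylium triflate 14 (not isolated)
Conditions: AgOTf (1.6 equiv), 2,6-di-tert-butyl-4-methylpyridine (2.0 equiv), 4 Å MS, CH2Cl2/toluene, 0.3 M, −78 → −30 °C, dark; Et3N quench, Et3N-washed silica
Reagents that add atoms: none
Why: In this silver-promoted SN1 etherification (Koenigs–Knorr-like activation of a heteroaryl thioether) Ag+ removes the thiolate and cation 14, with its 2-phenyl group pseudo-equatorial, is attacked pseudo-axially, anti to the phenyl and clear of the peri 5-O-allyl group, which sets the new C4 as R (2,4-trans), while 7 reacts only through oxygen and keeps its 4R centre because the hindered base keeps the medium acid-free.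

Step 12
Reactants: 15 5-O-allyl-beilschmieflavonoid B
Product: 16 beilschmieflavonoid B
Conditions: Pd(PPh3)4 (5 mol %), morpholine (5 equiv), THF, rt; neutral alumina
Reagents that add atoms: none
Why: In this Tsuji–Trost deallylation Pd(0) ionises only the aryl allyl ether and morpholine takes up the π-allyl unit, so the acid- and hydrogenolysis-labile dibenzylic ether and all four stereocentres are untouched.

## Compound list
1 | 3,4,5-trimethoxyphenol | COc1cc(O)cc(OC)c1OC | starting material
2 | 1-(6-hydroxy-2,3,4-trimethoxyphenyl)ethan-1-one | CC(=O)c1c(O)cc(OC)c(OC)c1OC | intermediate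
3 | (E)-3-(dimethylamino)-1-(6-hydroxy-2,3,4-trimethoxyphenyl)prop-2-en-1-one | CN(C)/C=C/C(=O)c1c(O)cc(OC)c(OC)c1OC | intermediate
4 | 5,6,7-trimethoxy-4H-chromen-4-one | O=c1ccoc2cc(OC)c(OC)c(OC)c12 | intermediate
5 | phenylboronic acid | OB(O)c1ccccc1 | starting material
6 | (S)-5,6,7-trimethoxy-2-phenylchroman-4-one | O=C1C[C@@H](c2ccccc2)Oc2cc(OC)c(OC)c(OC)c21 | intermediate
7 | (2S,4R)-5,6,7-trimethoxy-2-phenylchroman-4-ol | O[C@@H]1C[C@@H](c2ccccc2)Oc2cc(OC)c(OC)c(OC)c21 | intermediate
8 | 5-(dichloroboryloxy)-6,7-dimethoxy-4H-chromen-4-one (B–O=C chelate, not isolated) | O=c1ccoc2cc(OC)c(OC)c(OB(Cl)Cl)c12 | intermediate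
9 | 5-hydroxy-6,7-dimethoxy-4H-chromen-4-one | O=c1ccoc2cc(OC)c(OC)c(O)c12 | intermediate
10 | 5-(allyloxy)-6,7-dimethoxy-4H-chromen-4-one | O=c1ccoc2cc(OC)c(OC)c(OCC=C)c12 | intermediate
11 | (S)-5-(allyloxy)-6,7-dimethoxy-2-phenylchroman-4-one | O=C1C[C@@H](c2ccccc2)Oc2cc(OC)c(OC)c(OCC=C)c21 | intermediate
12 | (2S,4S)-5-(allyloxy)-6,7-dimethoxy-2-phenylchroman-4-ol | O[C@H]1C[C@@H](c2ccccc2)Oc2cc(OC)c(OC)c(OCC=C)c21 | intermediate
13 | 2-{[(2S,4R)-5-(allyloxy)-6,7-dimethoxy-2-phenylchroman-4-yl]sulfanyl}-1,3-benzothiazole | c1ccc2sc(S[C@@H]3C[C@@H](c4ccccc4)Oc4cc(OC)c(OC)c(OCC=C)c43)nc2c1 | intermediate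
14 | (S)-5-(allyloxy)-6,7-dimethoxy-2-phenylchroman-4-ylium triflate (not isolated) | [CH+]1C[C@@H](c2ccccc2)Oc2cc(OC)c(OC)c(OCC=C)c21.[O-]S(=O)(=O)C(F)(F)F | intermediate
15 | 5-O-allyl-beilschmieflavonoid B: (2S,4R)-5-(allyloxy)-6,7-dimethoxy-2-phenylchroman-4-yl (2S,4R)-5,6,7-trimethoxy-2-phenylchroman-4-yl ether | COc1cc2c(c(OCC=C)c1OC)[C@H](O[C@@H]1C[C@@H](c3ccccc3)Oc3cc(OC)c(OC)c(OC)c31)C[C@@H](c1ccccc1)O2 | intermediate
16 | beilschmieflavonoid B | COc1cc2c(c(O)c1OC)[C@H](O[C@@H]1C[C@@H](c3ccccc3)Oc3cc(OC)c(OC)c(OC)c31)C[C@@H](c1ccccc1)O2 | target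

## Count and risks
Total steps: 12. Longest linear sequence: 10 (steps 1, 2, 3, 6, 7, 8, 9, 10, 11, 12).

**Step 11, etherification.** The risks are loss of H-3 from the cation to give the flav-3-ene, C8 Friedel–Crafts attack, a slow hindered acceptor, and scrambling if acid builds up. The fallback sets out from 12 (with 7 as partner) and comes back at 16, so steps 10–12 drop out. It replaces the cation by a base-generated ortho-quinone methide. Alcohol 12 and p-toluenesulfinic acid in CH2Cl2 give, by SN1 sulfonylation, (2S,4R)-5-(allyloxy)-6,7-dimethoxy-2-phenyl-4-tosylchroman F1. Pd(PPh3)4 with more p-toluenesulfinic acid as allyl acceptor then frees the phenol to give the bench-stable (2S,4R)-6,7-dimethoxy-2-phenyl-4-tosylchroman-5-ol F2. Cs2CO3 in toluene at 0 °C expels sulfinate and forms the ortho-quinone methide (S)-6,7-dimethoxy-2-phenyl-2,3-dihydro-5H-chromen-5-one F3. This species cannot escape by a 1,5-H shift, because the ring holds C3 anti to the carbonyl. It is trapped by 7 (2–3 equiv, excess recovered) in an oxa-Michael addition anti to the phenyl group, which gives 16 directly. No acid is present, so neither 7 nor the trimethoxy half can ionise.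

**Step 5, ketoreductase on a bulky, di-ortho-substituted aryl ketone.** The risks are low activity or the wrong facial preference. The fallback sets out from 6 and comes back at 7. NaBH4 in THF/MeOH gives (2S,4S)-5,6,7-trimethoxy-2-phenylchroman-4-ol F4. Mitsunobu inversion with chloroacetic acid, PPh3 and DIAD gives (2S,4R)-5,6,7-trimethoxy-2-phenylchroman-4-yl chloroacetate F5. A lipase (Candida antarctica lipase B, pH 7 buffer/MTBE, 30 °C) then hydrolyses the (4R)-ester, which is the matched one by the Kazlauskas rule. This neutral hydrolysis gives 7 and leaves any (4S)-ester behind. An ester that ionises in water also collapses to the trans alcohol.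

**Step 8, Rh addition in the presence of the allyl ether.** The risks are a sluggish electron-rich acceptor and aryl–Rh attack on, or isomerisation of, the allyl group. The fallback sets out from 6 and comes back at 11. It differentiates the common chiral flavanone late instead of running a second asymmetric addition. BCl3 (1.2 equiv, CH2Cl2, −78 → −20 °C) gives the chelate (S)-5-(dichloroboryloxy)-6,7-dimethoxy-2-phenylchroman-4-one F6. Ice-water turns it into (S)-5-hydroxy-6,7-dimethoxy-2-phenylchroman-4-one F7. Base-free Tsuji–Trost O-allylation (allyl methyl carbonate, Pd(PPh3)4, THF, 50 °C) then gives 11 without the carbonate bases that racemise flavanones, with ee checked by chiral HPLC.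

## Further compounds
F1 | step 11 | (2S,4R)-5-(allyloxy)-6,7-dimethoxy-2-phenyl-4-tosylchroman | Cc1ccc(cc1)S(=O)(=O)[C@@H]1C[C@@H](c2ccccc2)Oc2cc(OC)c(OC)c(OCC=C)c21
F2 | step 11 | (2S,4R)-6,7-dimethoxy-2-phenyl-4-tosylchroman-5-ol | Cc1ccc(cc1)S(=O)(=O)[C@@H]1C[C@@H](c2ccccc2)Oc2cc(OC)c(OC)c(O)c21
F3 | step 11 | (S)-6,7-dimethoxy-2-phenyl-2,3-dihydro-5H-chromen-5-one (ortho-quinone methide) | O=C1C(OC)=C(OC)C=C2O[C@H](c3ccccc3)CC=C12
F4 | step 5 | (2S,4S)-5,6,7-trimethoxy-2-phenylchroman-4-ol | O[C@H]1C[C@@H](c2ccccc2)Oc2cc(OC)c(OC)c(OC)c21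
F5 | step 5 | (2S,4R)-5,6,7-trimethoxy-2-phenylchroman-4-yl chloroacetate | O=C(CCl)O[C@@H]1C[C@@H](c2ccccc2)Oc2cc(OC)c(OC)c(OC)c21
F6 | step 8 | (S)-5-(dichloroboryloxy)-6,7-dimethoxy-2-phenylchroman-4-one | O=C1C[C@@H](c2ccccc2)Oc2cc(OC)c(OC)c(OB(Cl)Cl)c21
F7 | step 8 | (S)-5-hydroxy-6,7-dimethoxy-2-phenylchroman-4-one | O=C1C[C@@H](c2ccccc2)Oc2cc(OC)c(OC)c(O)c21
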